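Which flask keeps more of its product as target, noon or autumn, and by how much?

| flask | substrate | gas | free catalyst | remark | time |
|---|---|---|---|---|---|
| violet | 1 mM (fed, over 30 s) | 0.44 mM (held) | 0.052 mol% | run made earlier |  |
| teal | 4 mM (fed, over 30 s) | 0.44 mM (held) | 0.052 mol% | run made earlier |  |
| noon | 2.0 mM | 0.44 mM | 0.052 mol% | everything together at the start | 5.0 min |
| autumn | 2.0 mM (fed, over 30 s) | 0.44 mM (held) | 0.052 mol% |  | 5.0 min |

| run | time / min | target / % | isomer of the product / % |
|---|---|---|---|
| violet | 0.833 | 5.5 | 1.8 |
| violet | 1.50 | 12.9 | 0 |
| violet | 2.50 | 18.4 | 0.5 |
| violet | 3.00 | 19.7 | 0.2 |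
| teal | 0.250 | 3.4 | 0 |
| teal | 0.500 | 7.8 | 0 |
| teal | 1.33 | 17.6 | 0 |
| teal | 3.00 | 31.4 | 0 |

(each reading ± 1 percentage point)

* the winner by share of target in all that became target or isomer of the product; "neither" if no more than 2 percentage points parts them (noon / autumn / neither)
* share of target in all that became target or isomer of the product, noon
* share of target in all that became target or isomer of the product, autumn

- at the start none of coupling partner is dissolved
- on the list of suspects stand: gas <-> coupling partner; catalyst intermediate B <-> free catalyst + target; coupling partner + catalyst intermediate A -> catalyst intermediate B; substrate + free catalyst <-> catalyst intermediate A; target + free catalyst <-> isomer of the product + free catalyst; 2 free catalyst -> spent catalyst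
- percentages count the whole charge, also what has not yet gone in

I first asked what sets the split. Free catalyst meets either substrate, which leads on to target, or target, which gives isomer. So free catalyst cancels, and new isomer per new target goes as r times target over substrate, with r a fixed ratio of two rate constants, a selectivity factor. Summed over a run, isomer as a fraction of the charge comes to about rΦ, while isomer stays small. Here x is the fraction converted, and Φ is ln(charge/substrate left) minus x. At 3.00 min teal had x of 31.4%, so Φ read 0.0629, the isomer clock I carried on. Its isomer read 0%, so a reading two standard deviations up allowed r as high as about 0.318, my rough ceiling.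

Next I asked how far each flask goes. At that time teal stood higher than violet, 31.4% against 19.7%. Both earlier runs were fed, and noon has everything in at the start, so for noon I made a plain guess: x of 62.8%, twice teal's. For autumn I took teal's x.

The share lost is rΦ/x: r times 0.575 for noon, r times 0.200 for autumn. How large must r be? The flasks part by more than 2 percentage points once r passes 0.0534, which is less than the ceiling. The readings allow r on either side of that value, so this was a judgement: I committed to autumn.

The forecast said neither, with 99% for noon and 98.5% for autumn. Of isomerisation it argued “it should be slow wherever substrate ties up the catalyst”.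

The flasks gave 93.8% for noon and 97.8% for autumn, so autumn won. The forecast's noon stood 5.2 points too high.

    gas ⇌ coupling partner, rate k1*(csat - [coupling partner]) (kL = 0.158 s⁻¹)
    catalyst intermediate B ⇌ free catalyst + target (K = 7.17 × 10⁻⁴ M, k = 178 s⁻¹)
    coupling partner + catalyst intermediate A → catalyst intermediate B (k = 4.91 × 10⁵ L mol⁻¹ s⁻¹)
    substrate + free catalyst ⇌ catalyst intermediate A (K = 14000 L mol⁻¹, k = 1.66 × 10⁵ L mol⁻¹ s⁻¹)
    target + free catalyst ⇌ isomer of the product + free catalyst, rate k5*[free catalyst]*[target] forward; the back reaction follows from the equilibrium constant (K = 2.10, k = 17000 L mol⁻¹ s⁻¹)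
    2 free catalyst → spent catalyst (k = 1.30 × 10⁶ L mol⁻¹ s⁻¹)

In autumn at 5.00 min, the relaxation half-life of target and isomer, by the step between them alone, was 108 min, long against the 5.0 min of the run, the picture of kinetic rather than thermodynamic control. Noon reached x of 64.5% and Φ of 0.391 with 4.03% isomer, which reads r as 0.103. On the carried 0.0629, that r gives 0.648% of the charge, and autumn, at x of 31.2%, held 0.673% at 5.00 min. A neighbouring flask, autumn with 0.13 mol% of free catalyst, held 0.710% isomer at 5.00 min.

(The runs stem from a simulated flask with constants of no real substance, and the scatter is random.)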